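**Plan**

Retrosynthesis: the aryl–vinyl C–C bond ortho to the phenol oxygen is cut first (Heck), then the two C–H bonds at C2 and C3 of the butanoate (hydrogenation of an enol acetate), then the enol O–acetyl bond, the phenol O–acyl bond (acetoacetylation) and the cinnamate C=C bond (Wittig).
Forward: the benzene ring, the only ring, is bought with Br and OH in place; the acrylate arm is joined first, the four-carbon acyl chain second, its acetate third and the hydroxy-methylbutenyl arm last; no ring is formed.
Enabling feature: C3 of the butanoate carries an acetoxy oxygen β to the C1 ester carbonyl, the O–C3–C2–C1(=O) pattern of a hydrogenated acetoacetate enol acetate, and the acetate carbonyl can chelate rhodium.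
Stereochemistry: the single stereocentre, (S) at C3, comes from ligand-controlled hydrogenation of the Z enol acetate; both E alkenes come from the Wittig and Heck reactions.

Key step: step 4

Assumption: the route is written for whichever enantiomer of Me-DuPhos delivers hydrogen to the face of the Z enol acetate that gives (S) at C3.

**Route**

Step 1
Reactants: 1 3-bromo-4-hydroxybenzaldehyde; 2 methyl (triphenylphosphoranylidene)acetate
Product: 3 methyl (E)-3-(3-bromo-4-hydroxyphenyl)acrylate
Conditions: 2 (1.2 equiv), toluene, 90 °C
Reagents that add atoms: none
Why: Wittig olefination with an ester-stabilised ylide, whose reversible addition and late oxaphosphetane collapse should give the E-cinnamate and which tolerates a free para-hydroxyl group.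

Step 2
Reactants: 3 methyl (E)-3-(3-bromo-4-hydroxyphenyl)acrylate; 4 2,2,6-trimethyl-4H-1,3-dioxin-4-one
Product: 6 methyl (E)-3-[3-bromo-4-(3-oxobutanoyloxy)phenyl]acrylate, via acetylketene 5 (not isolated)
Conditions: 4 (1.3 equiv), toluene, 110 °C, acetone distilled off
Reagents that add atoms: none
Why: Thermal retro-hetero-Diels–Alder cleavage of the dioxinone releases acetylketene, which the phenol O–H traps (acetoacetylation under neutral conditions), so the cinnamate and the C–Br bond should be untouched.

Step 3
Reactants: 6 methyl (E)-3-[3-bromo-4-(3-oxobutanoyloxy)phenyl]acrylate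
Product: 7 methyl (E)-3-[4-[(Z)-3-acetoxybut-2-enoyloxy]-3-bromophenyl]acrylate
Conditions: isopropenyl acetate (solvent), TsOH·H2O (5 mol %), 80 °C, acetone distilled off; any E isomer removed by chromatography
Reagents that add atoms: isopropenyl acetate, CC(=C)OC(C)=O
Why: Acid-catalysed enol acetylation by acyl exchange with isopropenyl acetate should acetylate the internally hydrogen-bonded enol of 6, whose enol oxygen lies cis to the ester carbonyl, and so give the Z enol acetate, while the electron-poor ring resists Pechmann-type cyclisation.

Step 4
Reactants: 7 methyl (E)-3-[4-[(Z)-3-acetoxybut-2-enoyloxy]-3-bromophenyl]acrylate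
Product: 8 methyl (E)-3-[4-[(S)-3-acetoxybutanoyloxy]-3-bromophenyl]acrylate
Conditions: [Rh(cod)(Me-DuPhos)]BF4 (1 mol %, ligand enantiomer chosen for (S)-8), H2 (3 bar), CH2Cl2, rt, stopped after one equivalent of H2
Reagents that add atoms: none
Why: This is a rhodium–bisphospholane asymmetric hydrogenation of a β-acyloxy acrylate, the closest known reaction type being the enantioselective hydrogenation of enol esters by cationic rhodium–DuPhos complexes. The acetate carbonyl and the C2=C3 double bond of 7 bind the cationic monovalent rhodium centre as a five-membered chelate, H2 adds oxidatively to give a trivalent rhodium dihydride, and migratory insertion followed by reductive elimination forms the C–H bonds at C3 and C2 on one face of the alkene. No ring is closed and no skeletal bond is made. The new stereocentre at C3 is controlled by the chosen enantiomer of the twofold-symmetric Me-DuPhos ligand acting on a single Z alkene geometry, and the (S) acetate is expected. The step needs chemoselectivity for the enol acetate over the cinnamate double bond and the C–Br bond, and the chelating acetate, which the cinnamate lacks, together with the low hydrogen pressure should secure it. The aprotic solvent should keep the aryl ester from solvolysis.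

Step 5
Reactants: 8 methyl (E)-3-[4-[(S)-3-acetoxybutanoyloxy]-3-bromophenyl]acrylate; 9 2-methylbut-3-en-2-ol
Product: 10 methyl (E)-3-[4-[(S)-3-acetoxybutanoyloxy]-3-[(E)-3-hydroxy-3-methylbut-1-enyl]phenyl]acrylate
Conditions: 9 (2 equiv), Pd2(dba)3 (2.5 mol %), [HP(t-Bu)3]BF4 (10 mol %), Cy2NMe (1.5 equiv), 1,4-dioxane, rt to 40 °C
Reagents that add atoms: none
Why: Mizoroki–Heck reaction in which oxidative addition of the aryl bromide to zerovalent palladium, syn insertion of the terminal alkene with aryl going to the unsubstituted carbon and syn β-hydride elimination should give the E-styrenyl tertiary alcohol, which has no carbinol hydrogen and cannot isomerise to a carbonyl compound, while the hindered amine at low temperature should spare the aryl ester and the β-acetoxy group and leave C3 untouched.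

**Compound list**

1 | 3-bromo-4-hydroxybenzaldehyde | O=Cc1ccc(O)c(Br)c1 | starting material
2 | methyl (triphenylphosphoranylidene)acetate | COC(=O)C=P(c1ccccc1)(c1ccccc1)c1ccccc1 | starting material
3 | methyl (E)-3-(3-bromo-4-hydroxyphenyl)acrylate | COC(=O)/C=C/c1ccc(O)c(Br)c1 | intermediate
4 | 2,2,6-trimethyl-4H-1,3-dioxin-4-one | CC1=CC(=O)OC(C)(C)O1 | starting material
5 | acetylketene | CC(=O)C=C=O | intermediate
6 | methyl (E)-3-[3-bromo-4-(3-oxobutanoyloxy)phenyl]acrylate | COC(=O)/C=C/c1ccc(OC(=O)CC(C)=O)c(Br)c1 | intermediate
7 | methyl (E)-3-[4-[(Z)-3-acetoxybut-2-enoyloxy]-3-bromophenyl]acrylate | COC(=O)/C=C/c1ccc(OC(=O)/C=C(/C)OC(C)=O)c(Br)c1 | intermediate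
8 | methyl (E)-3-[4-[(S)-3-acetoxybutanoyloxy]-3-bromophenyl]acrylate | COC(=O)/C=C/c1ccc(OC(=O)C[C@H](C)OC(C)=O)c(Br)c1 | intermediate
9 | 2-methylbut-3-en-2-ol | C=CC(C)(C)O | starting material
10 | methyl (E)-3-[4-[(S)-3-acetoxybutanoyloxy]-3-[(E)-3-hydroxy-3-methylbut-1-enyl]phenyl]acrylate | COC(=O)/C=C/c1ccc(OC(=O)C[C@H](C)OC(C)=O)c(/C=C/C(C)(C)O)c1 | target

**Count and risks**

Total steps: 5. Longest linear sequence: 5 steps (1 → 3 → 6 → 7 → 8 → 10).

Steps most likely to fail:

Step 4. The catalyst may discriminate poorly between the two faces of the Z enol acetate, or hydrogen may also be taken up by the cinnamate double bond. In that case the stereocentre would be bought and not made. Setting out from phenol 3, commercially available (S)-3-hydroxybutanoic acid (OC(=O)C[C@H](C)O) would be O-acetylated with acetyl chloride (neat, rt) to (S)-3-acetoxybutanoic acid F1. F1 would then be joined to 3 by Steglich esterification (DIC, catalytic DMAP, CH2Cl2, 0 °C), kept cold so that the activated acid does not lose acetic acid. This comes back to the route at compound 8.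

Step 3. The acetylation may not be fully Z-selective, and acid and heat may send the aryl acetoacetate back to acetylketene and phenol or scramble the acyl groups. The enol acetate would then be made from an alkyne and not from the keto ester. Setting out from 3, esterification with but-2-ynoic acid (DIC, catalytic DMAP, CH2Cl2, 0 °C) would give methyl (E)-3-[3-bromo-4-(but-2-ynoyloxy)phenyl]acrylate F2. Acetic acid would then be added across the triple bond under Ph3PAuCl/AgOTf catalysis (AcOH, toluene, 50 °C), a known trans-hydroacyloxylation of alkynes by monovalent gold. Acetate attacks C3 of the gold-bound ynoate from the face opposite the metal and protodeauration keeps the geometry, so the acetate should end up trans to the C2 hydrogen and cis to the ester. This comes back to the route at compound 7.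

Step 5. The amine base may trigger β-elimination of acetic acid from the 3-acetoxybutanoate or cleave the aryl ester before coupling is complete, and oxidative addition next to the acyloxy group may be slow. A base-free Stille coupling would replace the Heck reaction. Commercially available 2-methylbut-3-yn-2-ol would be hydrostannylated (Bu3SnH, PdCl2(PPh3)2 as catalyst, THF, rt) to (E)-2-methyl-4-(tributylstannyl)but-3-en-2-ol F3, the bulky carbinol directing tin to the terminal carbon. F3 would be coupled with bromide 8 (Pd(PPh3)4, CuI, DMF, 60 °C, no base) with retention of the alkene geometry. This sets out from compound 8 and comes back at compound 10.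

**Further compounds**

F1 | step 4 | (S)-3-acetoxybutanoic acid | OC(=O)C[C@H](C)OC(C)=O
F2 | step 3 | methyl (E)-3-[3-bromo-4-(but-2-ynoyloxy)phenyl]acrylate | COC(=O)/C=C/c1ccc(OC(=O)C#CC)c(Br)c1
F3 | step 5 | (E)-2-methyl-4-(tributylstannyl)but-3-en-2-ol | CCCC[Sn](CCCC)(CCCC)/C=C/C(C)(C)O
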